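The cyclohexane is cut at C1–C2 (C1 carries the oxane; C2 is the CH2 leading to C4(CH3)Cl). The acyclic precursor already holds the anti C3–Br/C4–Cl pair from a catalytic enantioselective bromochlorination; C2 is a primary bromide and C1 a CH between a temporary allyl ester and the keto ester that becomes oxane C3/C2. The key step exploits that C1 is α to oxane C3 and that the trans dihalide keeps the new ring in a chair with axial Br: in one flask it closes the carbocycle (6-exo-tet), expels the allyl ester as propene and CO2, and protonates the exocyclic enol anti to C3–Br, fixing C1. Allylation, bromolactonisation and methylenation finish the oxane.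

Key step: step 8

Remark: the ligand antipodes in steps 4 and 9 are taken to be those that deliver the configurations drawn; cyclohexane atoms are numbered C1 (oxane-bearing) to C6, with Br on C3 and Cl/CH3 on C4.

Step 1
Reactants: 1 4-bromobut-1-yne; 2 methyl chloroformate
Product: 3 methyl 5-bromopent-2-ynoate
Conditions: n-BuLi, THF, −78 °C; then ClCO2Me, −78 → −20 °C
Reagents that add atoms: methyl chloroformate (2), COC(=O)Cl
Why: C-acylation of a lithium acetylide with a chloroformate should give the ynoate cleanly, because deprotonation of the terminal alkyne at −78 °C is far faster than any attack on the primary bromide.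

Step 2
Reactants: 3 methyl 5-bromopent-2-ynoate
Product: 4 methyl (2Z)-5-bromo-3-methylpent-2-enoate
Conditions: Me2CuLi (from MeLi and CuI), THF, −78 °C; aq. NH4Cl quench at −78 °C
Reagents that add atoms: lithium dimethylcuprate, [Li+].C[Cu-]C
Why: Conjugate addition (syn-carbocupration) of the cuprate to the ynoate and protonation of the vinylcopper with retention should place the new methyl trans to the ester, which fixes the (Z)-trisubstituted alkene needed for the trans C3–Br/C4–Cl relationship; no stereocentre is formed.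

Step 3
Reactants: 4 methyl (2Z)-5-bromo-3-methylpent-2-enoate
Product: 5 (2Z)-5-bromo-3-methylpent-2-en-1-ol
Conditions: iBu2AlH (DIBAL-H, 2.2 equiv), CH2Cl2, −78 °C; Rochelle salt work-up
Reagents that add atoms: none
Why: 1,2-Reduction of the enoate with DIBAL-H at −78 °C should give the allylic alcohol without erosion of the alkene geometry and without touching the primary bromide.

Step 4
Reactants: 5 (2Z)-5-bromo-3-methylpent-2-en-1-ol
Product: 6 (2S,3S)-2,5-dibromo-3-chloro-3-methylpentan-1-ol
Conditions: NBS, ClTi(OiPr)3, chiral tridentate Schiff-base diol ligand (20 mol %), hexanes, −20 °C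
Reagents that add atoms: N-bromosuccinimide, O=C1CCC(=O)N1Br; chlorotitanium triisopropoxide, CC(C)O[Ti](Cl)(OC(C)C)OC(C)C
Why: Titanium-mediated catalytic enantioselective bromochlorination of an allylic alcohol: the titanium-bound substrate forms a bromonium ion on the face chosen by the chiral ligand and titanium-bound chloride opens it anti at the tertiary carbon, so both stereocentres are set together by catalyst control and their relative configuration by anti addition to the (Z)-alkene.

Step 5
Reactants: 6 (2S,3S)-2,5-dibromo-3-chloro-3-methylpentan-1-ol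
Product: 7 (2S,3S)-2,5-dibromo-3-chloro-3-methylpentyl trifluoromethanesulfonate
Conditions: Tf2O, 2,6-lutidine, CH2Cl2, −78 °C; used at once
Reagents that add atoms: trifluoromethanesulfonic anhydride, O=S(=O)(OS(=O)(=O)C(F)(F)F)C(F)(F)F
Why: O-Sulfonylation of the primary alcohol with a hindered pyridine base should give the triflate, the one leaving group reactive enough for SN2 displacement next to the bromine-bearing carbon, while the stereocentres are not touched.

Step 6
Reactants: 7 (2S,3S)-2,5-dibromo-3-chloro-3-methylpentyl trifluoromethanesulfonate; 8 allyl acetate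
Product: 9 prop-2-en-1-yl (4S,5S)-4,7-dibromo-5-chloro-5-methylheptanoate
Conditions: allyl acetate, LiN(iPr)2 (LDA), THF, −78 °C; then 7, −78 → −40 °C
Reagents that add atoms: allyl acetate (8), CC(=O)OCC=C
Why: SN2 alkylation of an ester lithium enolate by the primary triflate at low temperature should occur only at the triflate, since both alkyl bromides and the tertiary chloride are far less reactive, and it attaches the future C1 to C6.

Step 7
Reactants: 9 prop-2-en-1-yl (4S,5S)-4,7-dibromo-5-chloro-5-methylheptanoate; 10 dimethyl oxalate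
Product: 11 1-methyl 4-(prop-2-en-1-yl) 3-[(2S,3S)-2,5-dibromo-3-chloro-3-methylpentyl]-2-oxobutanedioate (C3 epimers, largely enolised)
Conditions: LiN(iPr)2 (2.1 equiv), THF, −78 °C; dimethyl oxalate; AcOH quench
Reagents that add atoms: dimethyl oxalate (10), COC(=O)C(=O)OC
Why: Crossed Claisen condensation of the ester enolate with non-enolisable dimethyl oxalate should give the α-oxalyl ester, whose CH (future ring C1) is now a soft, doubly activated pro-nucleophile; trapping at −78 °C outruns attack of the enolate on either bromide.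

Step 8
Reactants: 11 1-methyl 4-(prop-2-en-1-yl) 3-[(2S,3S)-2,5-dibromo-3-chloro-3-methylpentyl]-2-oxobutanedioate
Product: 15 methyl 2-[(1S,3S,4S)-3-bromo-4-chloro-4-methylcyclohexyl]-2-oxoacetate, via cyclised allyl keto diester 12 (not isolated), via keto acid 13 (not isolated), via exocyclic enol 14 (not isolated)
Conditions: Cs2CO3, MeCN, 0 → 25 °C; then HCO2H (excess), Et3N, Pd(OAc)2 (5 mol %), PPh3 (20 mol %), 25 °C
Reagents that add atoms: none
Why: Cs2CO3 deprotonates the enolised 1,3-dicarbonyl CH of 11 and the soft carbanion displaces the primary bromide, closing the cyclohexane by 6-exo-tet C-alkylation (the classical cycloalkylation of a β-keto ester); 3-exo-tet attack on the secondary bromide is blocked by its neopentyl-type environment and O-alkylation would need an eight-membered ring. Zerovalent palladium, formed from Pd(OAc)2 and PPh3, then ionises the allyl ester of 12, formate reduces the allyl fragment to propene, and the β-keto acid 13 loses CO2 to the exocyclic enol 14 (deallylation–decarboxylation of an allyl β-keto ester). The only new stereocentre, ring C1, is created when 14 ketonises: the trans C3–Br/C4–Cl pair holds the ring in the chair with both halogens axial and the methyl equatorial, the axial C3–Br screens the axial face of C1, and the proton is delivered from the equatorial side, which leaves the keto ester cis to bromine (1S). This is the kinetic and less stable epimer, in line with the known ketonisation of exocyclic cyclohexyl enols from the less hindered equatorial side. The step needs C- over O-alkylation, six- over three-membered closure and protonation without re-enolisation; ring size, the hindered secondary bromide and the weakly acidic formic acid buffer at 25 °C should secure these.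

Step 9
Reactants: 15 methyl 2-[(1S,3S,4S)-3-bromo-4-chloro-4-methylcyclohexyl]-2-oxoacetate
Product: 16 methyl (2S)-2-[(1S,3S,4S)-3-bromo-4-chloro-4-methylcyclohexyl]-2-hydroxypent-4-enoate
Conditions: Sn(CH2CH=CH2)4, In(OTf)3 (10 mol %), chiral C2-symmetric N,N'-dioxide ligand (12 mol %), CH2Cl2, 0 °C
Reagents that add atoms: tetraallylstannane, C=CC[Sn](CC=C)(CC=C)CC=C
Why: Lewis-acid-catalysed enantioselective allylation of an α-keto ester: the chiral In(OTf)3–N,N'-dioxide complex should chelate the 1,2-dicarbonyl unit and direct allyl transfer to the Re face of the ketone, setting the (2S) tertiary carbinol (oxane C3) by catalyst control because the adjacent ring carbon offers no local bias.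

Step 10
Reactants: 16 methyl (2S)-2-[(1S,3S,4S)-3-bromo-4-chloro-4-methylcyclohexyl]-2-hydroxypent-4-enoate
Product: 17 methyl (2S)-2-[(1S,3S,4S)-3-bromo-4-chloro-4-methylcyclohexyl]-2-hydroxy-5-methylhex-4-enoate
Conditions: 2-methylbut-2-ene (excess), second-generation Grubbs catalyst (H2IMes)(PCy3)Cl2Ru=CHPh (5 mol %), CH2Cl2, 40 °C
Reagents that add atoms: 2-methylbut-2-ene, CC=C(C)C
Why: Olefin cross-metathesis with excess 2-methylbut-2-ene should convert the terminal vinyl group into the trisubstituted prenyl alkene under neutral conditions that leave the halides, the tertiary alcohol and all stereocentres untouched.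

Step 11
Reactants: 17 methyl (2S)-2-[(1S,3S,4S)-3-bromo-4-chloro-4-methylcyclohexyl]-2-hydroxy-5-methylhex-4-enoate
Product: 18 (2S)-2-[(1S,3S,4S)-3-bromo-4-chloro-4-methylcyclohexyl]-2-hydroxy-5-methylhex-4-enoic acid
Conditions: LiOH·H2O, THF–H2O, 0 → 25 °C; then 1 M HCl to pH 3 at 0 °C
Reagents that add atoms: lithium hydroxide monohydrate, [Li+].[OH-].O
Why: Saponification of the methyl ester, assisted by the neighbouring hydroxyl, should give the α-hydroxy acid at or below room temperature without displacement or elimination of the halides.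

Step 12
Reactants: 18 (2S)-2-[(1S,3S,4S)-3-bromo-4-chloro-4-methylcyclohexyl]-2-hydroxy-5-methylhex-4-enoic acid
Product: 19 (3S,5R)-5-bromo-3-[(1S,3S,4S)-3-bromo-4-chloro-4-methylcyclohexyl]-3-hydroxy-6,6-dimethyloxan-2-one
Conditions: NBS, NaHCO3, MeCN, −20 → 0 °C, dark
Reagents that add atoms: N-bromosuccinimide, O=C1CCC(=O)N1Br
Why: 6-endo bromolactonisation: the carboxylate should open the bromonium ion of the prenyl alkene at its tertiary carbon (Markovnikov) through a chair transition state with the large cyclohexyl group equatorial and the hydroxyl axial, and anti addition then places bromine equatorial and cis to the cyclohexyl group, which sets oxane C5 as (R) by 1,3-induction from C3.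

Step 13
Reactants: 19 (3S,5R)-5-bromo-3-[(1S,3S,4S)-3-bromo-4-chloro-4-methylcyclohexyl]-3-hydroxy-6,6-dimethyloxan-2-one
Product: 20 (3S,5R)-5-bromo-3-[(1S,3S,4S)-3-bromo-4-chloro-4-methylcyclohexyl]-6,6-dimethyl-2-methylideneoxan-3-ol
Conditions: Cp2TiMe2 (4 equiv), toluene–THF, 65 °C, dark; filtration through basic Al2O3
Reagents that add atoms: dimethyltitanocene Cp2TiMe2, C[Ti](C)(C1C=CC=C1)C1C=CC=C1
Why: Petasis methylenation: thermolysis of Cp2TiMe2 generates Cp2Ti=CH2, which should convert the lactone carbonyl into the exocyclic enol ether through an oxatitanacyclobutane under non-acidic conditions; the quaternary C3 prevents migration of the double bond into the ring, and excess reagent covers the free hydroxyl, which is released on work-up.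

Compound list
1 | 4-bromobut-1-yne | C#CCCBr | starting material
2 | methyl chloroformate | COC(=O)Cl | starting material
3 | methyl 5-bromopent-2-ynoate | COC(=O)C#CCCBr | intermediate
4 | methyl (2Z)-5-bromo-3-methylpent-2-enoate | COC(=O)/C=C(/C)CCBr | intermediate
5 | (2Z)-5-bromo-3-methylpent-2-en-1-ol | OC/C=C(/C)CCBr | intermediate
6 | (2S,3S)-2,5-dibromo-3-chloro-3-methylpentan-1-ol | BrCC[C@](C)(Cl)[C@@H](Br)CO | intermediate
7 | (2S,3S)-2,5-dibromo-3-chloro-3-methylpentyl trifluoromethanesulfonate | BrCC[C@](C)(Cl)[C@@H](Br)COS(=O)(=O)C(F)(F)F | intermediate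
8 | allyl acetate (prop-2-en-1-yl acetate) | CC(=O)OCC=C | starting material
9 | prop-2-en-1-yl (4S,5S)-4,7-dibromo-5-chloro-5-methylheptanoate | BrCC[C@](C)(Cl)[C@@H](Br)CCC(=O)OCC=C | intermediate
10 | dimethyl oxalate | COC(=O)C(=O)OC | starting material
11 | 1-methyl 4-(prop-2-en-1-yl) 3-[(2S,3S)-2,5-dibromo-3-chloro-3-methylpentyl]-2-oxobutanedioate (C3 epimers, largely enolised) | BrCC[C@](C)(Cl)[C@@H](Br)CC(C(=O)OCC=C)C(=O)C(=O)OC | intermediate
12 | prop-2-en-1-yl (3S,4S)-3-bromo-4-chloro-1-(2-methoxy-2-oxoacetyl)-4-methylcyclohexane-1-carboxylate (C1 epimers) | C=CCOC(=O)C1(C(=O)C(=O)OC)CC[C@](C)(Cl)[C@@H](Br)C1 | intermediate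
13 | (3S,4S)-3-bromo-4-chloro-1-(2-methoxy-2-oxoacetyl)-4-methylcyclohexane-1-carboxylic acid (C1 epimers) | OC(=O)C1(C(=O)C(=O)OC)CC[C@](C)(Cl)[C@@H](Br)C1 | intermediate
14 | methyl 2-[(3S,4S)-3-bromo-4-chloro-4-methylcyclohexylidene]-2-hydroxyacetate | COC(=O)C(O)=C1CC[C@](C)(Cl)[C@@H](Br)C1 | intermediate
15 | methyl 2-[(1S,3S,4S)-3-bromo-4-chloro-4-methylcyclohexyl]-2-oxoacetate | COC(=O)C(=O)[C@H]1CC[C@](C)(Cl)[C@@H](Br)C1 | intermediate
16 | methyl (2S)-2-[(1S,3S,4S)-3-bromo-4-chloro-4-methylcyclohexyl]-2-hydroxypent-4-enoate | C=CC[C@@](O)(C(=O)OC)[C@H]1CC[C@](C)(Cl)[C@@H](Br)C1 | intermediate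
17 | methyl (2S)-2-[(1S,3S,4S)-3-bromo-4-chloro-4-methylcyclohexyl]-2-hydroxy-5-methylhex-4-enoate | CC(C)=CC[C@@](O)(C(=O)OC)[C@H]1CC[C@](C)(Cl)[C@@H](Br)C1 | intermediate
18 | (2S)-2-[(1S,3S,4S)-3-bromo-4-chloro-4-methylcyclohexyl]-2-hydroxy-5-methylhex-4-enoic acid | CC(C)=CC[C@@](O)(C(=O)O)[C@H]1CC[C@](C)(Cl)[C@@H](Br)C1 | intermediate
19 | (3S,5R)-5-bromo-3-[(1S,3S,4S)-3-bromo-4-chloro-4-methylcyclohexyl]-3-hydroxy-6,6-dimethyloxan-2-one | O=C1OC(C)(C)[C@H](Br)C[C@]1(O)[C@H]1CC[C@](C)(Cl)[C@@H](Br)C1 | intermediate
20 | (3S,5R)-5-bromo-3-[(1S,3S,4S)-3-bromo-4-chloro-4-methylcyclohexyl]-6,6-dimethyl-2-methylideneoxan-3-ol | C=C1OC(C)(C)[C@H](Br)C[C@]1(O)[C@H]1CC[C@](C)(Cl)[C@@H](Br)C1 | target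

Total step count: 13. Longest linear sequence: 13 steps (1 → 20).

Steps most likely to fail

Step 8. The soft enolate may close slowly or partly at the secondary bromide (three-membered ring). The kinetic preference in the ketonisation may also be eroded by re-enolisation of the keto ester in the amine-containing medium, which would let C1 drift to the more stable trans arrangement. The fallback sets out from 7 and returns at 15. Methyl pyruvate is condensed with 1,1-dimethylhydrazine to methyl 2-(2,2-dimethylhydrazinylidene)propanoate F1. Its lithium aza-enolate (LiN(iPr)2, THF, −78 °C) is alkylated by 7 to methyl (5S,6S)-5,8-dibromo-6-chloro-2-(2,2-dimethylhydrazinylidene)-6-methyloctanoate F2. A second portion of LiN(iPr)2 (THF–DMPU, −78 → 0 °C) closes the same C1–C2 bond by aza-enolate alkylation to methyl 2-[(3S,4S)-3-bromo-4-chloro-4-methylcyclohexyl]-2-(2,2-dimethylhydrazinylidene)acetate F3. Buffered CuCl2 (aq. THF, pH 7) releases methyl 2-[(3S,4S)-3-bromo-4-chloro-4-methylcyclohexyl]-2-oxoacetate F4 as a C1 epimer mixture. LiN(SiMe3)2 (THF, −78 °C) then regenerates the exocyclic lithium enolate, and a quench at −78 °C with 2,6-di-tert-butylphenol should protonate it from the equatorial side under strictly non-equilibrating conditions to give 15.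

Step 9. The allyl transfer may discriminate poorly between the two faces of the ketone, since the ring carbon next to it gives no bias, and Lewis-acid-promoted enolisation may erode C1. The fallback sets out from 15 and returns at 18, replacing steps 9 to 11 by auxiliary control. Hydrogenation with RuCl2[(S)-BINAP] or its antipode, chosen for the (S)-carbinol (H2, MeOH), should give methyl (2S)-2-[(1S,3S,4S)-3-bromo-4-chloro-4-methylcyclohexyl]-2-hydroxyacetate F5. LiOH·H2O (THF–H2O) gives (2S)-2-[(1S,3S,4S)-3-bromo-4-chloro-4-methylcyclohexyl]-2-hydroxyacetic acid F6. Pivalaldehyde with catalytic TsOH (pentane, removal of water) gives the cis acetal (2S,5S)-5-[(1S,3S,4S)-3-bromo-4-chloro-4-methylcyclohexyl]-2-tert-butyl-1,3-dioxolan-4-one F7. LiN(iPr)2 (THF, −78 °C) and prenyl bromide then add the prenyl group anti to tert-butyl (self-regeneration of the stereocentre) to give (2S,5S)-5-[(1S,3S,4S)-3-bromo-4-chloro-4-methylcyclohexyl]-2-tert-butyl-5-(3-methylbut-2-en-1-yl)-1,3-dioxolan-4-one F8. KOH in aqueous MeOH releases 18.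

Step 12. The free tertiary hydroxyl may compete with the carboxylate for the bromonium ion (five-membered ether formation), and the chair transition state may show only a weak facial bias, so that diastereocontrol at oxane C5 is lost. The fallback sets out from 17 and returns at 19, masking the hydroxyl and moving face selection to a catalyst. TESOTf and 2,6-lutidine give methyl (2S)-2-[(1S,3S,4S)-3-bromo-4-chloro-4-methylcyclohexyl]-5-methyl-2-[(triethylsilyl)oxy]hex-4-enoate F9. Me3SnOH (1,2-dichloroethane, 70 °C) gives (2S)-2-[(1S,3S,4S)-3-bromo-4-chloro-4-methylcyclohexyl]-5-methyl-2-[(triethylsilyl)oxy]hex-4-enoic acid F10. NBS with the cinchona-alkaloid catalyst (DHQD)2PHAL (catalyst-controlled bromolactonisation) should give (3S,5R)-5-bromo-3-[(1S,3S,4S)-3-bromo-4-chloro-4-methylcyclohexyl]-6,6-dimethyl-3-[(triethylsilyl)oxy]oxan-2-one F11. HF·pyridine then frees 19.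

Further compounds
F1 | step 8 | methyl 2-(2,2-dimethylhydrazinylidene)propanoate | COC(=O)C(C)=NN(C)C
F2 | step 8 | methyl (5S,6S)-5,8-dibromo-6-chloro-2-(2,2-dimethylhydrazinylidene)-6-methyloctanoate | BrCC[C@](C)(Cl)[C@@H](Br)CCC(=NN(C)C)C(=O)OC
F3 | step 8 | methyl 2-[(3S,4S)-3-bromo-4-chloro-4-methylcyclohexyl]-2-(2,2-dimethylhydrazinylidene)acetate (C1 epimers) | COC(=O)C(=NN(C)C)C1CC[C@](C)(Cl)[C@@H](Br)C1
F4 | step 8 | methyl 2-[(3S,4S)-3-bromo-4-chloro-4-methylcyclohexyl]-2-oxoacetate (C1 epimer mixture) | COC(=O)C(=O)C1CC[C@](C)(Cl)[C@@H](Br)C1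
F5 | step 9 | methyl (2S)-2-[(1S,3S,4S)-3-bromo-4-chloro-4-methylcyclohexyl]-2-hydroxyacetate | COC(=O)[C@@H](O)[C@H]1CC[C@](C)(Cl)[C@@H](Br)C1
F6 | step 9 | (2S)-2-[(1S,3S,4S)-3-bromo-4-chloro-4-methylcyclohexyl]-2-hydroxyacetic acid | OC(=O)[C@@H](O)[C@H]1CC[C@](C)(Cl)[C@@H](Br)C1
F7 | step 9 | (2S,5S)-5-[(1S,3S,4S)-3-bromo-4-chloro-4-methylcyclohexyl]-2-tert-butyl-1,3-dioxolan-4-one | O=C1O[C@@H](C(C)(C)C)O[C@H]1[C@H]2CC[C@](C)(Cl)[C@@H](Br)C2
F8 | step 9 | (2S,5S)-5-[(1S,3S,4S)-3-bromo-4-chloro-4-methylcyclohexyl]-2-tert-butyl-5-(3-methylbut-2-en-1-yl)-1,3-dioxolan-4-one | O=C1O[C@@H](C(C)(C)C)O[C@@]1(CC=C(C)C)[C@H]2CC[C@](C)(Cl)[C@@H](Br)C2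
F9 | step 12 | methyl (2S)-2-[(1S,3S,4S)-3-bromo-4-chloro-4-methylcyclohexyl]-5-methyl-2-[(triethylsilyl)oxy]hex-4-enoate | CC(C)=CC[C@@](O[Si](CC)(CC)CC)(C(=O)OC)[C@H]1CC[C@](C)(Cl)[C@@H](Br)C1
F10 | step 12 | (2S)-2-[(1S,3S,4S)-3-bromo-4-chloro-4-methylcyclohexyl]-5-methyl-2-[(triethylsilyl)oxy]hex-4-enoic acid | CC(C)=CC[C@@](O[Si](CC)(CC)CC)(C(=O)O)[C@H]1CC[C@](C)(Cl)[C@@H](Br)C1
F11 | step 12 | (3S,5R)-5-bromo-3-[(1S,3S,4S)-3-bromo-4-chloro-4-methylcyclohexyl]-6,6-dimethyl-3-[(triethylsilyl)oxy]oxan-2-one | O=C1OC(C)(C)[C@H](Br)C[C@]1(O[Si](CC)(CC)CC)[C@H]1CC[C@](C)(Cl)[C@@H](Br)C1
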